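With daucane numbering (C1 methyl-bearing fusion carbon, C4 carbinol, C5 fusion CH, C6 anisoyloxy, C8=C9 alkene, C10 angeloyloxy), the hydroazulene is disconnected at C1–C5 and C8–C9. A gold-catalysed intramolecular (4+3) cycloaddition of an allene (C9=C10=C1) with a siloxydiene (C5=C6–C7=C8) closes the cyclopentane and the cycloheptene at once. It exploits the 1,3-related oxygens on C4 and C6: tied into a temporary dioxasiline ring, they fix the diene geometry and let the C4 carbinol, taken from (S)-terpinen-4-ol, control C5, C1 and C8. The precursor is an open-chain allene-diene; a later singlet-oxygen ene reaction moves the C9=C10 alkene to C8=C9 and installs the 10α oxygen.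

Key step: step 7

Remark on numbering: daucane = bicyclo[5.3.0]decane with CH3 on C1, isopropyl on C4 and CH3 on C8; five-membered ring C1–C2–C3–C4–C5, seven-membered ring C1–C5–C6–C7–C8–C9–C10; β is the face of the C1 methyl group.
Assumption: (S)-terpinen-4-ol is used in enantiopure form (commercial material is upgraded beforehand if necessary).

Step 1
Reactants: 1 (S)-terpinen-4-ol
Product: 3 (3S)-3-hydroxy-6-oxo-3-(propan-2-yl)heptanal, via ozonide 2 (not isolated)
Conditions: O3, CH2Cl2, −78 °C; then Me2S, −78 °C to rt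
Reagents that add atoms: ozone, [O-][O+]=O
Why: Ozonolysis (Criegee mechanism, reductive work-up) cleaves the only C=C bond and turns its two carbons into the C6 aldehyde and the C1 methyl ketone, leaving the C4 carbinol stereocentre of 1 untouched; 3 is used crude because it equilibrates with a cyclic hemiketal.

Step 2
Reactants: 3 (3S)-3-hydroxy-6-oxo-3-(propan-2-yl)heptanal; 4 (E)-1-bromoprop-1-ene
Product: 5 (5S,8E)-5,7-dihydroxy-5-(propan-2-yl)dec-8-en-2-one (both C7 epimers)
Conditions: CrCl2 (4 equiv), NiCl2 (2 mol%), DMF, rt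
Reagents that add atoms: none
Why: Nozaki–Hiyama–Kishi coupling: the alkenylchromium species formed from 4 with retention of the E geometry adds to the aldehyde but not to the ketone and tolerates the free tertiary hydroxyl; the new carbinol is a mixture of epimers that is erased in step 3.

Step 3
Reactants: 5 (5S,8E)-5,7-dihydroxy-5-(propan-2-yl)dec-8-en-2-one
Product: 6 (5S,8E)-5-hydroxy-5-(propan-2-yl)dec-8-ene-2,7-dione
Conditions: MnO2 (excess), CH2Cl2, rt
Reagents that add atoms: none
Why: Allylic oxidation with MnO2 is selective for the secondary allylic alcohol and neutral, so the tertiary aldol unit neither dehydrates nor undergoes retro-aldol cleavage.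

Step 4
Reactants: 6 (5S,8E)-5-hydroxy-5-(propan-2-yl)dec-8-ene-2,7-dione
Product: 7 4-[(4R)-2,2,4-tri(propan-2-yl)-6-[(E)-prop-1-en-1-yl]-4H-1,3,2-dioxasilin-4-yl]butan-2-one
Conditions: iPr2Si(OTf)2 (1.05 equiv), Et3N, CH2Cl2, −78 to 0 °C
Reagents that add atoms: di(propan-2-yl)silyl bis(trifluoromethanesulfonate), CC(C)[Si](OS(=O)(=O)C(F)(F)F)(OS(=O)(=O)C(F)(F)F)C(C)C
Why: Silylene tethering by soft enolisation: after O-silylation of the C4 hydroxyl the second Si–OTf is delivered to the C6 carbonyl oxygen through a six-membered ring and Et3N removes a C5 proton, so only the enone (not the remote methyl ketone) becomes a cross-conjugated silyl dienol ether whose C5=C6 geometry is locked by the ring.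

Step 5
Reactants: 7 4-[(4R)-2,2,4-tri(propan-2-yl)-6-[(E)-prop-1-en-1-yl]-4H-1,3,2-dioxasilin-4-yl]butan-2-one
Product: 9 methyl 3-methyl-5-[(4R)-2,2,4-tri(propan-2-yl)-6-[(E)-prop-1-en-1-yl]-4H-1,3,2-dioxasilin-4-yl]pent-1-yn-3-yl carbonate (both C3 epimers), via bromomagnesium alkoxide 8 (not isolated)
Conditions: HC≡CMgBr, THF, −20 to 0 °C; then ClCO2Me, 0 °C to rt
Reagents that add atoms: ethynylmagnesium bromide, C#C[Mg]Br; methyl chloroformate, COC(=O)Cl
Why: Grignard 1,2-addition to the only carbonyl group left, then O-acylation of the tertiary alkoxide in the same flask; the new carbinol centre is irrelevant because it becomes the sp2 allene carbon C1.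

Step 6
Reactants: 9 methyl propargylic carbonate
Product: 10 (4R)-4-(3-methylpenta-3,4-dien-1-yl)-2,2,4-tri(propan-2-yl)-6-[(E)-prop-1-en-1-yl]-4H-1,3,2-dioxasiline
Conditions: Pd2(dba)3·CHCl3 (2.5 mol%), PBu3 (10 mol%), HCO2NH4 (2 equiv), THF, rt
Reagents that add atoms: none
Why: Tsuji-type hydrogenolysis of a propargylic carbonate: zerovalent palladium ionises the carbonate in the SN2' sense to an allenylpalladium species, formate supplies hydride and reductive elimination gives the terminal 1,1-disubstituted allene while the silyl dienol ether is untouched.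

Step 7
Reactants: 10 allene-diene
Product: 12 4β,6-[di(propan-2-yl)silanediyldioxy]dauca-6,9-diene (trans-fused; 1β-CH3, 5α-H, 8α-H, 8β-CH3), via gold carbene 11 (not isolated)
Conditions: IPrAuNTf2 (5 mol%; IPr = 1,3-bis(2,6-diisopropylphenyl)imidazol-2-ylidene), 4 Å molecular sieves, CH2Cl2, 0 °C to rt
Reagents that add atoms: none
Why: Cationic monovalent gold activates the allene as a gold-bound allyl cation spanning C1–C10–C9, which adds across the diene termini in a concerted (4+3) cycloaddition (C1–C5 and C9–C8), and the gold carbene 11 left at C10 collapses by 1,2-hydride shift from C9 to the C9=C10 alkene, C1 having no hydrogen. The closest known reaction type is the gold- or platinum-catalysed intramolecular (4+3) cycloaddition of allenedienes with three-atom tethers, which gives trans-fused bicyclo[5.3.0]decadienes. The cyclopentane closes in the 5-exo sense through C1–C5 and the cycloheptene is closed by the cycloaddition itself through C9–C8 (7-endo in stepwise terms). C5 is controlled by the dioxasiline ring, which holds O4 syn to O6 so that the tether reaches only one diene face and O4 and C6 become cis on the cyclopentane; C1 follows from the extended (exo-like) transition state, which places its methyl group anti to H5; C8 follows from suprafacial addition to the (E,E)-diene, which places H8 cis to H5. The step needs the hydride shift to outrun the ring-contracting 1,2-alkyl shift and needs the allene to be safe from oxygen nucleophiles, which the strongly donating carbene ligand and the silylene mask on the C4 hydroxyl should secure.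

Step 8
Reactants: 12 silylene-bridged cycloadduct
Product: 13 4β-hydroxydauc-9-en-6-one (1β-CH3, 5α-H, 8β-CH3)
Conditions: HF·pyridine, pyridine/THF, 0 °C
Reagents that add atoms: none
Why: Fluoride cleaves both Si–O bonds and the liberated enol tautomerises to the C6 ketone; the weakly acidic medium avoids epimerisation at C5 and retro-aldol cleavage of the tertiary aldol.

Step 9
Reactants: 13 4β-hydroxydauc-9-en-6-one
Product: 14 dauc-9-ene-4β,6α-diol
Conditions: Me4NBH(OAc)3, MeCN/AcOH, −20 °C
Reagents that add atoms: none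
Why: Evans–Saksena hydroxyl-directed reduction: the C4 hydroxyl exchanges onto boron and hydride is delivered intramolecularly to the β face of the C6 carbonyl, giving the anti-1,3-diol with the 6α-hydroxyl; the unactivated alkene does not react.

Step 10
Reactants: 14 dauc-9-ene-4β,6α-diol; 15 4-methoxybenzoyl chloride
Product: 16 6α-(4-methoxybenzoyloxy)dauc-9-en-4β-ol
Conditions: pyridine, DMAP (cat.), CH2Cl2, 0 °C to rt
Reagents that add atoms: none
Why: DMAP-catalysed acylation (nucleophilic catalysis) takes place only at the secondary C6 hydroxyl, the C4 hydroxyl being tertiary and shielded by the isopropyl group.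

Step 11
Reactants: 16 6α-(4-methoxybenzoyloxy)dauc-9-en-4β-ol
Product: 18 6α-(4-methoxybenzoyloxy)dauc-8-ene-4β,10α-diol, via hydroperoxide 17 (not isolated)
Conditions: O2, visible light, tetraphenylporphyrin (cat.), CDCl3, 0 °C; then PPh3, rt
Reagents that add atoms: dioxygen, O=O
Why: Schenck ene reaction: singlet oxygen can only bond to C10 and abstract H8, the sole allylic hydrogen, and does so suprafacially on the α face where H8 lies (also the face anti to the axial C1 methyl), so the hydroperoxide arises at C10α with the alkene shifted to C8=C9, and PPh3 reduces the O–O bond with retention.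

Step 12
Reactants: 18 6α-(4-methoxybenzoyloxy)dauc-8-ene-4β,10α-diol; 19 angelic acid
Product: 21 10α-angeloyloxy-6α-(4-methoxybenzoyloxy)dauc-8-en-4β-ol (target), via mixed anhydride 20 (not isolated)
Conditions: 2,4,6-trichlorobenzoyl chloride, Et3N, toluene, rt; then 18, 80 °C
Reagents that add atoms: none
Why: Yamaguchi esterification through the mixed anhydride 20, run without DMAP to keep the Z geometry of the angelate; only the secondary allylic C10 hydroxyl is acylated, the tertiary C4 hydroxyl is not.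

Compound list
1 | (S)-terpinen-4-ol, (1S)-4-methyl-1-(propan-2-yl)cyclohex-3-en-1-ol | CC1=CC[C@](O)(C(C)C)CC1 | starting material
2 | secondary ozonide of 1, 1-methyl-4-(propan-2-yl)-7,8,9-trioxabicyclo[4.2.1]nonan-4-ol (carbinol centre as in 1) | CC12CC[C@@](O)(C(C)C)CC(OO1)O2 | intermediate
3 | (3S)-3-hydroxy-6-oxo-3-(propan-2-yl)heptanal | O=CC[C@](O)(C(C)C)CCC(C)=O | intermediate
4 | (E)-1-bromoprop-1-ene | C/C=C/Br | starting material
5 | (5S,8E)-5,7-dihydroxy-5-(propan-2-yl)dec-8-en-2-one (both C7 epimers) | C/C=C/C(O)C[C@](O)(C(C)C)CCC(C)=O | intermediate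
6 | (5S,8E)-5-hydroxy-5-(propan-2-yl)dec-8-ene-2,7-dione | C/C=C/C(=O)C[C@](O)(C(C)C)CCC(C)=O | intermediate
7 | 4-[(4R)-2,2,4-tri(propan-2-yl)-6-[(E)-prop-1-en-1-yl]-4H-1,3,2-dioxasilin-4-yl]butan-2-one | C/C=C/C1=C[C@](C(C)C)(CCC(C)=O)O[Si](C(C)C)(C(C)C)O1 | intermediate
8 | bromomagnesium alkoxide of the tertiary propargylic alcohol formed from 7 (both carbinol epimers) | C/C=C/C1=C[C@](C(C)C)(CCC(C)(O[Mg]Br)C#C)O[Si](C(C)C)(C(C)C)O1 | intermediate
9 | methyl 3-methyl-5-[(4R)-2,2,4-tri(propan-2-yl)-6-[(E)-prop-1-en-1-yl]-4H-1,3,2-dioxasilin-4-yl]pent-1-yn-3-yl carbonate (both C3 epimers) | C/C=C/C1=C[C@](C(C)C)(CCC(C)(OC(=O)OC)C#C)O[Si](C(C)C)(C(C)C)O1 | intermediate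
10 | (4R)-4-(3-methylpenta-3,4-dien-1-yl)-2,2,4-tri(propan-2-yl)-6-[(E)-prop-1-en-1-yl]-4H-1,3,2-dioxasiline | C/C=C/C1=C[C@](C(C)C)(CCC(C)=C=C)O[Si](C(C)C)(C(C)C)O1 | intermediate
11 | gold carbene at C10 of the cycloadduct (monovalent gold, IPr ligand, NTf2 counter-ion) | CC(C)c1cccc(C(C)C)c1-n1cc[n+](-c2c(C(C)C)cccc2C(C)C)c1[Au]=C1C[C@@H](C)C=C3[C@@H]2[C@]1(C)CC[C@@]2(O[Si](C(C)C)(C(C)C)O3)C(C)C.O=S(=O)([N-]S(=O)(=O)C(F)(F)F)C(F)(F)F | intermediate
12 | 4β,6-[di(propan-2-yl)silanediyldioxy]dauca-6,9-diene (trans-fused; 1β-CH3, 5α-H, 8α-H, 8β-CH3) | C1=C[C@@H](C)C=C3[C@@H]2[C@]1(C)CC[C@@]2(O[Si](C(C)C)(C(C)C)O3)C(C)C | intermediate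
13 | 4β-hydroxydauc-9-en-6-one (1β-CH3, 5α-H, 8β-CH3) | C1=C[C@@H](C)CC(=O)[C@@H]2[C@]1(C)CC[C@@]2(O)C(C)C | intermediate
14 | dauc-9-ene-4β,6α-diol | C1=C[C@@H](C)C[C@H](O)[C@@H]2[C@]1(C)CC[C@@]2(O)C(C)C | intermediate
15 | 4-methoxybenzoyl chloride | COc1ccc(cc1)C(Cl)=O | starting material
16 | 6α-(4-methoxybenzoyloxy)dauc-9-en-4β-ol | C1=C[C@@H](C)C[C@H](OC(=O)c3ccc(OC)cc3)[C@@H]2[C@]1(C)CC[C@@]2(O)C(C)C | intermediate
17 | 10α-hydroperoxy-6α-(4-methoxybenzoyloxy)dauc-8-en-4β-ol | OO[C@@H]1C=C(C)C[C@H](OC(=O)c3ccc(OC)cc3)[C@@H]2[C@]1(C)CC[C@@]2(O)C(C)C | intermediate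
18 | 6α-(4-methoxybenzoyloxy)dauc-8-ene-4β,10α-diol | O[C@@H]1C=C(C)C[C@H](OC(=O)c3ccc(OC)cc3)[C@@H]2[C@]1(C)CC[C@@]2(O)C(C)C | intermediate
19 | angelic acid, (Z)-2-methylbut-2-enoic acid | C/C=C(/C)C(=O)O | starting material
20 | angelic 2,4,6-trichlorobenzoic anhydride | C/C=C(/C)C(=O)OC(=O)c1c(Cl)cc(Cl)cc1Cl | intermediate
21 | 10α-angeloyloxy-6α-(4-methoxybenzoyloxy)dauc-8-en-4β-ol | C/C=C(/C)C(=O)O[C@@H]1C=C(C)C[C@H](OC(=O)c2ccc(OC)cc2)[C@@H]2[C@]1(C)CC[C@@]2(O)C(C)C | target

Total step count: 12. Longest linear sequence: 12 steps (from 1).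

Steps most likely to fail

Step 7. The gold carbene may undergo ring-contracting 1,2-alkyl shift (formal (4+2) product), the siloxydiene may close at C6 in a (3+2) sense or be protodesilylated, and ring-fusion selectivity may erode. The fallback sets out from 7 and returns at 12, forming the same two bonds by a 2-alkoxyallyl-cation (4+3) cycloaddition. Addition of 1-ethoxyvinyllithium (ethyl vinyl ether, t-BuLi, THF, −78 °C) to ketone 7 gives the tertiary 2-ethoxyallylic alcohol F1. Ionisation with Tf2O/2,6-lutidine (CH2Cl2, −78 °C) and aqueous work-up should give, by intramolecular (4+3) cycloaddition of the ethoxyallyl cation onto the same tethered diene, the C10 ketone 4β,6-[di(propan-2-yl)silanediyldioxy]dauc-6-en-10-one F2. KHMDS/PhNTf2 converts it (only C9 can be deprotonated) into the dienyl triflate F3, and formate reduction (Pd(OAc)2, PPh3, HCO2H, Bu3N, DMF) gives 12.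

Step 11. The cis-disubstituted cycloheptene may react too slowly with singlet oxygen, so that photodegradation competes, or H8 may be poorly aligned for abstraction. The fallback sets out from 16 and returns at 18. Epoxidation with mCPBA/NaHCO3 (CH2Cl2, 0 °C) should occur on the α face, anti to the axial C1 methyl group, to give 9α,10α-epoxy-6α-(4-methoxybenzoyloxy)daucan-4β-ol F4. Diethylaluminium 2,2,6,6-tetramethylpiperidide (from Et2AlCl and LiTMP, toluene, 0 °C) then isomerises the epoxide by syn-abstraction of H8 to the allylic alcohol 18.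

Step 4. Silylation of the hindered tertiary hydroxyl may be slow, allowing oxa-Michael closure of the hydroxy enone or silyl enol ether formation at the methyl ketone, and the dioxasiline may hydrolyse on isolation. The fallback sets out from 6 and returns at 7, installing the tether in two stages. Chlorodi(propan-2-yl)silane/imidazole/DMAP (DMF) gives the hydrosilyl ether (5S,8E)-5-{[di(propan-2-yl)silyl]oxy}-5-(propan-2-yl)dec-8-ene-2,7-dione F5. N-Bromosuccinimide (CH2Cl2, 0 °C) converts Si–H into Si–Br to give the bromosilyl ether F6, and Et3N closes the ring onto the enone oxygen with loss of a C5 proton to give 7.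

Further compounds
F1 | step 7 | 2-ethoxy-3-methyl-5-[(4R)-2,2,4-tri(propan-2-yl)-6-[(E)-prop-1-en-1-yl]-4H-1,3,2-dioxasilin-4-yl]pent-1-en-3-ol (both C3 epimers) | C/C=C/C1=C[C@](C(C)C)(CCC(C)(O)C(=C)OCC)O[Si](C(C)C)(C(C)C)O1
F2 | step 7 | 4β,6-[di(propan-2-yl)silanediyldioxy]dauc-6-en-10-one (1β-CH3, 5α-H, 8β-CH3) | O=C1C[C@@H](C)C=C3[C@@H]2[C@]1(C)CC[C@@]2(O[Si](C(C)C)(C(C)C)O3)C(C)C
F3 | step 7 | 4β,6-[di(propan-2-yl)silanediyldioxy]dauca-6,9-dien-10-yl trifluoromethanesulfonate | FC(F)(F)S(=O)(=O)OC1=C[C@@H](C)C=C3[C@@H]2[C@]1(C)CC[C@@]2(O[Si](C(C)C)(C(C)C)O3)C(C)C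
F4 | step 11 | 9α,10α-epoxy-6α-(4-methoxybenzoyloxy)daucan-4β-ol (8β-CH3) | O1[C@@H]2[C@H]1[C@@H](C)C[C@H](OC(=O)c3ccc(OC)cc3)[C@@H]3[C@]2(C)CC[C@@]3(O)C(C)C
F5 | step 4 | (5S,8E)-5-{[di(propan-2-yl)silyl]oxy}-5-(propan-2-yl)dec-8-ene-2,7-dione | C/C=C/C(=O)C[C@](O[SiH](C(C)C)C(C)C)(C(C)C)CCC(C)=O
F6 | step 4 | (5S,8E)-5-{[bromodi(propan-2-yl)silyl]oxy}-5-(propan-2-yl)dec-8-ene-2,7-dione | C/C=C/C(=O)C[C@](O[Si](Br)(C(C)C)C(C)C)(C(C)C)CCC(C)=O
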